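**Strategy.** The side chain (C1' on the ring, C12' the terminal CH2OH) is cut at C3'–C4', the sp2–sp3 junction of the skipped 1,5-diene C2'=C3'/C6'=C7'. In one operation the terminal vinyl group of a 1,3-diene (future C4'–C5') is hydroborated with 9-BBN, the two trisubstituted alkenes staying inert, and the homoallylborane is cross-coupled (B-alkyl Suzuki–Miyaura) with an (E)-vinyl iodide on the stereodefined, ketal-masked cyclohexenol ring, with retention of the C2'=C3' geometry. The precursors are a bis-silylated nona-1,3,7-triene and an iodobutenyl cyclohexenol. The ring stereotriad derives from a quinone monoketal, the C9' carbinol from a catalytic asymmetric propargylation.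

Key step: step 13

Remark: the sense of induction of the two chiral catalysts (steps 4 and 10) is assigned by analogy with their closest substrate classes; both antipodes of each catalyst are available, and 2,3,4-trimethoxyphenol is taken as a catalogue chemical.

**Route**

Step 1
Reactants: 1 but-2-yn-1-ol
Product: 3 (E)-3-iodobut-2-en-1-ol, via alkenylzirconocene chloride 2 (not isolated)
Conditions: i-Bu2AlH (1 equiv), THF, 0 °C; then Cp2ZrCl2/i-Bu2AlH (Cp2Zr(H)Cl formed in the flask), 0 °C to rt; then I2, −78 to 0 °C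
Reagents that add atoms: iodine, II
Why: Syn hydrozirconation of the aluminium alkoxide of the 2-alkyne should place zirconium on C3, remote from oxygen, and iodinolysis of the C–Zr bond with retention should give the (E)-vinyl iodide (hydrozirconation–iodination).

Step 2
Reactants: 3 (E)-3-iodobut-2-en-1-ol
Product: 4 (E)-1-bromo-3-iodobut-2-ene
Conditions: CBr4, PPh3, CH2Cl2, 0 °C
Reagents that add atoms: carbon tetrabromide, BrC(Br)(Br)Br
Why: The Appel reaction displaces the oxyphosphonium of the primary allylic alcohol by bromide in an SN2 sense and leaves the vinyl iodide and its geometry untouched.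

Step 3
Reactants: 5 2,3,4-trimethoxyphenol
Product: 6 2,3,4,4-tetramethoxycyclohexa-2,5-dien-1-one
Conditions: PhI(OAc)2, MeOH, 0 °C
Reagents that add atoms: methanol, CO
Why: Hypervalent-iodine oxidative dearomatisation of a para-methoxyphenol in methanol traps the phenoxenium ion at C4 and should give the para-quinone monoketal.

Step 4
Reactants: 6 2,3,4,4-tetramethoxycyclohexa-2,5-dien-1-one
Product: 7 (5R)-2,3,4,4-tetramethoxy-5-methylcyclohex-2-en-1-one
Conditions: Me2Zn, Cu(OTf)2 (cat.), (S)-binaphthyl-2,2'-diyl N,N-bis[(R)-1-phenylethyl]phosphoramidite (cat.), toluene, −25 °C; aq. NH4Cl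
Reagents that add atoms: dimethylzinc, C[Zn]C
Why: Copper-catalysed asymmetric conjugate addition can engage only the unsubstituted C5=C6 enone, because the C2=C3 enone is a deactivated vinylogous ester, and the chiral phosphoramidite–copper complex selects the enantioface so that C5 should become R.

Step 5
Reactants: 7 (5R)-2,3,4,4-tetramethoxy-5-methylcyclohex-2-en-1-one; 4 (E)-1-bromo-3-iodobut-2-ene
Product: 9 (5R,6R)-6-[(2E)-3-iodobut-2-en-1-yl]-2,3,4,4-tetramethoxy-5-methylcyclohex-2-en-1-one, via lithium dienolate 8 (not isolated)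
Conditions: LiN(SiMe3)2, THF, −78 °C; then 4, DMPU, −78 to −20 °C; aq. NH4Cl
Reagents that add atoms: none
Why: Deprotonation is possible only at C6, and enolate alkylation (SN2 at the allylic bromide) should occur on the face opposite the adjacent C5 methyl group, giving the trans-5,6 product, which is also the thermodynamically preferred one.

Step 6
Reactants: 9 (5R,6R)-6-[(2E)-3-iodobut-2-en-1-yl]-2,3,4,4-tetramethoxy-5-methylcyclohex-2-en-1-one
Product: 10 (1R,5R,6R)-6-[(2E)-3-iodobut-2-en-1-yl]-2,3,4,4-tetramethoxy-5-methylcyclohex-2-en-1-ol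
Conditions: LiBH(s-Bu)3 (L-Selectride), THF, −78 °C; aq. NH4Cl
Reagents that add atoms: none
Why: The bulky trialkylborohydride should add 1,2 to the β,β-disubstituted enone from the face opposite the C6 side chain (equatorial-type attack, as in 2-alkylcyclohexanone reductions), which sets C1 as R with the hydroxyl cis to the C6 substituent.

Step 7
Reactants: 11 prop-2-yn-1-ol
Product: 13 (E)-3-iodo-2-methylprop-2-en-1-ol, via alkenylalane 12 (not isolated)
Conditions: Me3Al, Cp2ZrCl2 (cat.), CH2Cl2, 0 °C to rt; then I2, THF, −30 to 0 °C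
Reagents that add atoms: trimethylaluminium, C[Al](C)C; iodine, II
Why: Zirconium-catalysed Negishi carboalumination adds methyl and aluminium syn across the terminal alkyne with methyl on the internal carbon, and iodinolysis with retention should give the (E)-vinyl iodide.

Step 8
Reactants: 13 (E)-3-iodo-2-methylprop-2-en-1-ol
Product: 14 tert-butyl{[(2E)-3-iodo-2-methylprop-2-en-1-yl]oxy}dimethylsilane
Conditions: TBSCl, imidazole, CH2Cl2, rt
Reagents that add atoms: tert-butyldimethylsilyl chloride, CC(C)(C)[Si](C)(C)Cl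
Why: Imidazole-mediated silylation of a primary alcohol is a standard protection that leaves the vinyl iodide unchanged.

Step 9
Reactants: 14 tert-butyl{[(2E)-3-iodo-2-methylprop-2-en-1-yl]oxy}dimethylsilane
Product: 16 (2E)-4-{[tert-butyl(dimethyl)silyl]oxy}-3-methylbut-2-enal, via vinyllithium 15 (not isolated)
Conditions: t-BuLi (2 equiv), Et2O, −78 °C; then DMF, −78 to 0 °C; aq. NH4Cl
Reagents that add atoms: N,N-dimethylformamide, CN(C)C=O
Why: Iodine–lithium exchange proceeds with retention of alkene geometry, and formylation of the vinyllithium with DMF (Bouveault aldehyde synthesis) should give the (E)-enal.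

Step 10
Reactants: 16 (2E)-4-{[tert-butyl(dimethyl)silyl]oxy}-3-methylbut-2-enal
Product: 17 (4S,5E)-7-{[tert-butyl(dimethyl)silyl]oxy}-6-methylhept-5-en-1-yn-4-ol
Conditions: allenylboronic acid pinacol ester, (S)-3,3'-bis(2,4,6-triisopropylphenyl)-1,1'-binaphthyl-2,2'-diyl hydrogen phosphate (cat.), 4 Å molecular sieves, toluene, −20 °C
Reagents that add atoms: allenylboronic acid pinacol ester, C=C=CB1OC(C)(C)C(C)(C)O1
Why: In this chiral phosphoric acid-catalysed propargylation the allenylboronate adds through a closed six-membered SE2' transition state organised by hydrogen bonds from the catalyst to a boronate oxygen and the formyl hydrogen, which should direct attack to the Si face of the enal and set the carbinol as S.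

Step 11
Reactants: 17 (4S,5E)-7-{[tert-butyl(dimethyl)silyl]oxy}-6-methylhept-5-en-1-yn-4-ol
Product: 18 (4S,5E)-4,7-bis{[tert-butyl(dimethyl)silyl]oxy}-6-methylhept-5-en-1-yne
Conditions: TBSCl, imidazole, DMF, rt
Reagents that add atoms: tert-butyldimethylsilyl chloride, CC(C)(C)[Si](C)(C)Cl
Why: Standard silylation of the secondary allylic alcohol protects it for the organometallic steps without touching the stereocentre.

Step 12
Reactants: 18 (4S,5E)-4,7-bis{[tert-butyl(dimethyl)silyl]oxy}-6-methylhept-5-en-1-yne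
Product: 20 (3E,6S,7E)-6,9-bis{[tert-butyl(dimethyl)silyl]oxy}-4,8-dimethylnona-1,3,7-triene, via alkenylalane 19 (not isolated)
Conditions: Me3Al, Cp2ZrCl2 (cat.), CH2Cl2, 0 °C to rt; evaporate; then vinyl bromide, ZnCl2 (cat.), Pd(PPh3)4 (cat.), THF, rt
Reagents that add atoms: trimethylaluminium, C[Al](C)C; vinyl bromide, C=CBr
Why: Negishi carboalumination adds methyl and aluminium syn across the terminal alkyne, and the palladium-catalysed, zinc-assisted Negishi coupling of the alkenylalane with vinyl bromide proceeds with retention, so the (3E)-diene should result.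

Step 13
Reactants: 20 (3E,6S,7E)-6,9-bis{[tert-butyl(dimethyl)silyl]oxy}-4,8-dimethylnona-1,3,7-triene; 10 (1R,5R,6R)-6-[(2E)-3-iodobut-2-en-1-yl]-2,3,4,4-tetramethoxy-5-methylcyclohex-2-en-1-ol
Product: 22 (1R,5R,6R)-6-[(2E,6E,9S,10E)-9,12-bis{[tert-butyl(dimethyl)silyl]oxy}-3,7,11-trimethyldodeca-2,6,10-trien-1-yl]-2,3,4,4-tetramethoxy-5-methylcyclohex-2-en-1-ol, via homoallyl-9-BBN borane 21 (not isolated)
Conditions: 9-BBN, THF, 0 °C to rt; then 10, Pd(dppf)Cl2 (cat.), AsPh3 (cat.), Cs2CO3, DMF/THF/H2O, rt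
Reagents that add atoms: none
Why: 9-BBN should add its B–H bond only across the monosubstituted terminus of the 1,3-diene of 20 (boron on the terminal CH2, anti-Markovnikov), because both trisubstituted alkenes are far too hindered for this dialkylborane and 10 is added only afterwards; oxidative addition of zerovalent palladium into the C–I bond of 10, transmetalation of the hydroxyborate of 21 and reductive elimination then form the C3'–C4' sp2–sp3 bond. The closest known reaction type is the B-alkyl Suzuki–Miyaura coupling of alkyl-9-BBN reagents with 1-methylalkenyl iodides, a standard way to trisubstituted alkenes in polyketide and terpenoid synthesis. No ring is closed and no stereocentre is created; the E geometry of C2'=C3' is carried over from 10 because oxidative addition and reductive elimination are stereoretentive at sp2 carbon. The step needs clean mono-hydroboration (secured by the substitution pattern of 20), suppression of β-hydride elimination from the homoallylpalladium intermediate (wide-bite-angle dppf, AsPh3 co-ligand, room temperature), and survival of the free C1 hydroxyl, the acid-labile ketal and both silyl ethers, all of which are inert to mild aqueous carbonate.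

Step 14
Reactants: 22 (1R,5R,6R)-6-[(2E,6E,9S,10E)-9,12-bis{[tert-butyl(dimethyl)silyl]oxy}-3,7,11-trimethyldodeca-2,6,10-trien-1-yl]-2,3,4,4-tetramethoxy-5-methylcyclohex-2-en-1-ol
Product: 24 (4R,5R,6R)-4-hydroxy-5-[(2E,6E,9S,10E)-9,12-dihydroxy-3,7,11-trimethyldodeca-2,6,10-trien-1-yl]-2,3-dimethoxy-6-methylcyclohex-2-en-1-one, via triol ketal 23 (not isolated)
Conditions: Bu4NF, THF, 0 °C to rt; then 1 M aq. HCl to pH 2–3, 0 °C; NaHCO3
Reagents that add atoms: water, O
Why: Fluoride should cleave both silyl ethers, and brief mild aqueous acid then hydrolyses the dimethyl ketal through an oxocarbenium ion stabilised by the adjacent dimethoxyalkene, releasing the 2,3-dimethoxyenone without touching any stereocentre.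

**Compound list**

1 | but-2-yn-1-ol | CC#CCO | starting material
2 | chlorobis(cyclopentadienyl)[(E)-4-(diisobutylalumanyloxy)but-2-en-2-yl]zirconium (formed in the flask) | CC(C)C[Al](CC(C)C)OC/C=C(\C)[Zr+2]Cl.c1cc[cH-]c1.c1cc[cH-]c1 | intermediate
3 | (E)-3-iodobut-2-en-1-ol | OC/C=C(\C)I | intermediate
4 | (E)-1-bromo-3-iodobut-2-ene | BrC/C=C(\C)I | intermediate
5 | 2,3,4-trimethoxyphenol | COc1ccc(O)c(OC)c1OC | starting material
6 | 2,3,4,4-tetramethoxycyclohexa-2,5-dien-1-one | COC1=C(OC)C(OC)(OC)C=CC1=O | intermediate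
7 | (5R)-2,3,4,4-tetramethoxy-5-methylcyclohex-2-en-1-one | COC1=C(OC)C(=O)C[C@@H](C)C1(OC)OC | intermediate
8 | lithium dienolate of 7 (O–Li on C1, C1=C6; formed in the flask) | COC1=C(OC)C(O[Li])=C[C@@H](C)C1(OC)OC | intermediate
9 | (5R,6R)-6-[(2E)-3-iodobut-2-en-1-yl]-2,3,4,4-tetramethoxy-5-methylcyclohex-2-en-1-one | COC1=C(OC)C(=O)[C@H](C/C=C(\C)I)[C@@H](C)C1(OC)OC | intermediate
10 | (1R,5R,6R)-6-[(2E)-3-iodobut-2-en-1-yl]-2,3,4,4-tetramethoxy-5-methylcyclohex-2-en-1-ol | COC1=C(OC)[C@H](O)[C@H](C/C=C(\C)I)[C@@H](C)C1(OC)OC | intermediate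
11 | prop-2-yn-1-ol | C#CCO | starting material
12 | (E)-[3-(dimethylalumanyloxy)-2-methylprop-1-en-1-yl]dimethylaluminium (formed in the flask) | C[Al](C)/C=C(\C)CO[Al](C)C | intermediate
13 | (E)-3-iodo-2-methylprop-2-en-1-ol | I/C=C(\C)CO | intermediate
14 | tert-butyl{[(2E)-3-iodo-2-methylprop-2-en-1-yl]oxy}dimethylsilane | I/C=C(\C)CO[Si](C)(C)C(C)(C)C | intermediate
15 | (E)-[3-(tert-butyldimethylsilyloxy)-2-methylprop-1-en-1-yl]lithium (formed in the flask) | [Li]/C=C(\C)CO[Si](C)(C)C(C)(C)C | intermediate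
16 | (2E)-4-{[tert-butyl(dimethyl)silyl]oxy}-3-methylbut-2-enal | O=C/C=C(\C)CO[Si](C)(C)C(C)(C)C | intermediate
17 | (4S,5E)-7-{[tert-butyl(dimethyl)silyl]oxy}-6-methylhept-5-en-1-yn-4-ol | C#CC[C@H](O)/C=C(\C)CO[Si](C)(C)C(C)(C)C | intermediate
18 | (4S,5E)-4,7-bis{[tert-butyl(dimethyl)silyl]oxy}-6-methylhept-5-en-1-yne | C#CC[C@H](O[Si](C)(C)C(C)(C)C)/C=C(\C)CO[Si](C)(C)C(C)(C)C | intermediate
19 | [(1E,4S,5E)-4,7-bis(tert-butyldimethylsilyloxy)-2,6-dimethylhepta-1,5-dien-1-yl]dimethylaluminium (formed in the flask) | C[Al](C)/C=C(\C)C[C@H](O[Si](C)(C)C(C)(C)C)/C=C(\C)CO[Si](C)(C)C(C)(C)C | intermediate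
20 | (3E,6S,7E)-6,9-bis{[tert-butyl(dimethyl)silyl]oxy}-4,8-dimethylnona-1,3,7-triene | C=C/C=C(\C)C[C@H](O[Si](C)(C)C(C)(C)C)/C=C(\C)CO[Si](C)(C)C(C)(C)C | intermediate
21 | 9-[(3E,6S,7E)-6,9-bis(tert-butyldimethylsilyloxy)-4,8-dimethylnona-3,7-dien-1-yl]-9-borabicyclo[3.3.1]nonane (formed in the flask) | B1(CC/C=C(\C)C[C@H](O[Si](C)(C)C(C)(C)C)/C=C(\C)CO[Si](C)(C)C(C)(C)C)C2CCCC1CCC2 | intermediate
22 | (1R,5R,6R)-6-[(2E,6E,9S,10E)-9,12-bis{[tert-butyl(dimethyl)silyl]oxy}-3,7,11-trimethyldodeca-2,6,10-trien-1-yl]-2,3,4,4-tetramethoxy-5-methylcyclohex-2-en-1-ol | COC1=C(OC)[C@H](O)[C@H](C/C=C(\C)CC/C=C(\C)C[C@H](O[Si](C)(C)C(C)(C)C)/C=C(\C)CO[Si](C)(C)C(C)(C)C)[C@@H](C)C1(OC)OC | intermediate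
23 | (1R,5R,6R)-6-[(2E,6E,9S,10E)-9,12-dihydroxy-3,7,11-trimethyldodeca-2,6,10-trien-1-yl]-2,3,4,4-tetramethoxy-5-methylcyclohex-2-en-1-ol (formed in the flask) | COC1=C(OC)[C@H](O)[C@H](C/C=C(\C)CC/C=C(\C)C[C@H](O)/C=C(\C)CO)[C@@H](C)C1(OC)OC | intermediate
24 | (4R,5R,6R)-4-hydroxy-5-[(2E,6E,9S,10E)-9,12-dihydroxy-3,7,11-trimethyldodeca-2,6,10-trien-1-yl]-2,3-dimethoxy-6-methylcyclohex-2-en-1-one | COC1=C(OC)[C@H](O)[C@H](C/C=C(\C)CC/C=C(\C)C[C@H](O)/C=C(\C)CO)[C@@H](C)C1=O | target

**Step count**

Total step count: 14. Longest linear sequence: 8 steps (steps 7 to 14).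

**Steps most likely to fail**

Step 13. The hydroboration may not stop cleanly at the terminal CH2 of the diene (allylic borane isomers, over-hydroboration), or the homoallylpalladium intermediate may lose the fragment by β-hydride elimination before C–C bond formation. The fallback avoids diene hydroboration and boron altogether. It sets out from 18, whose carboalumination gives alkenylalane 19 as in step 12. Conversion of 19 into its alanate with n-BuLi and opening of ethylene oxide should give the homoallylic alcohol (3E,6S,7E)-6,9-bis{[tert-butyl(dimethyl)silyl]oxy}-4,8-dimethylnona-3,7-dien-1-ol F1. Iodination (I2, PPh3, imidazole, CH2Cl2) gives the primary iodide (3E,6S,7E)-6,9-bis{[tert-butyl(dimethyl)silyl]oxy}-1-iodo-4,8-dimethylnona-3,7-diene F2. Zinc insertion (Zn dust, LiCl, THF) gives the homoallylzinc iodide F3. Negishi homoallyl–alkenyl coupling of F3 (used in excess to allow for the free hydroxyl) with 10 under Pd(dppf)Cl2 catalysis in THF/DMF comes back to the route at 22.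

Step 6. Hydride delivery may show poor facial selectivity, so that the C1 epimer with the hydroxyl trans to the side chain forms in quantity. The fallback makes that epimer on purpose and inverts it. It sets out from 9: Luche reduction (NaBH4, CeCl3·7H2O, MeOH, −40 °C; small hydride, axial attack) should give the (1S,5R,6R)-alcohol F4. Mitsunobu inversion (4-nitrobenzoic acid, PPh3, DIAD, toluene, 0 °C) gives the (1R)-4-nitrobenzoate F5, and methanolysis (K2CO3, MeOH) comes back to the route at 10.

Step 14. While the ketal is hydrolysed, acid may also dehydrate the ring hydroxy enone towards an aromatic phenol or ionise the side-chain allylic alcohols (1,3-transposition). The fallback moves the acid step in front of the coupling, so that the last step uses fluoride only. It sets out from 10 and borane 21: hydrolysis of the ketal of 10 (oxalic acid, THF/H2O, 0 °C) should give (4R,5R,6R)-4-hydroxy-5-[(2E)-3-iodobut-2-en-1-yl]-2,3-dimethoxy-6-methylcyclohex-2-en-1-one F6. B-alkyl Suzuki–Miyaura coupling of F6 with 21 (Pd(dppf)Cl2, AsPh3, K3PO4, DMF/THF/H2O, rt) gives the 9',12'-bis(tert-butyldimethylsilyl) ether of the target F7. Desilylation with HF·pyridine in pyridine/THF at 0 °C comes back to the route at 24.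

**Further compounds**

F1 | step 13 | (3E,6S,7E)-6,9-bis{[tert-butyl(dimethyl)silyl]oxy}-4,8-dimethylnona-3,7-dien-1-ol | OCC/C=C(\C)C[C@H](O[Si](C)(C)C(C)(C)C)/C=C(\C)CO[Si](C)(C)C(C)(C)C
F2 | step 13 | (3E,6S,7E)-6,9-bis{[tert-butyl(dimethyl)silyl]oxy}-1-iodo-4,8-dimethylnona-3,7-diene | ICC/C=C(\C)C[C@H](O[Si](C)(C)C(C)(C)C)/C=C(\C)CO[Si](C)(C)C(C)(C)C
F3 | step 13 | [(3E,6S,7E)-6,9-bis(tert-butyldimethylsilyloxy)-4,8-dimethylnona-3,7-dien-1-yl]zinc iodide | I[Zn]CC/C=C(\C)C[C@H](O[Si](C)(C)C(C)(C)C)/C=C(\C)CO[Si](C)(C)C(C)(C)C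
F4 | step 6 | (1S,5R,6R)-6-[(2E)-3-iodobut-2-en-1-yl]-2,3,4,4-tetramethoxy-5-methylcyclohex-2-en-1-ol | COC1=C(OC)[C@@H](O)[C@H](C/C=C(\C)I)[C@@H](C)C1(OC)OC
F5 | step 6 | (1R,5R,6R)-6-[(2E)-3-iodobut-2-en-1-yl]-2,3,4,4-tetramethoxy-5-methylcyclohex-2-en-1-yl 4-nitrobenzoate | COC1=C(OC)[C@H](OC(=O)c2ccc(cc2)[N+](=O)[O-])[C@H](C/C=C(\C)I)[C@@H](C)C1(OC)OC
F6 | step 14 | (4R,5R,6R)-4-hydroxy-5-[(2E)-3-iodobut-2-en-1-yl]-2,3-dimethoxy-6-methylcyclohex-2-en-1-one | COC1=C(OC)[C@H](O)[C@H](C/C=C(\C)I)[C@@H](C)C1=O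
F7 | step 14 | (4R,5R,6R)-5-[(2E,6E,9S,10E)-9,12-bis{[tert-butyl(dimethyl)silyl]oxy}-3,7,11-trimethyldodeca-2,6,10-trien-1-yl]-4-hydroxy-2,3-dimethoxy-6-methylcyclohex-2-en-1-one | COC1=C(OC)[C@H](O)[C@H](C/C=C(\C)CC/C=C(\C)C[C@H](O[Si](C)(C)C(C)(C)C)/C=C(\C)CO[Si](C)(C)C(C)(C)C)[C@@H](C)C1=O
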